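All runs are calculated with made-up constants.

Set the amounts side by side: the flask and the gamma run hold 2.0 µM of initiator against 2.9 µM of impurity, the epsilon run holds 2 µM against 1.4 µM, and 2.0 × 10⁻⁴ M of free monomer is fed into each over 3.0 min.

common to all: free monomer 2.0 × 10⁻⁴ M (fed, over 3.0 min)

| run | initiator | impurity | remark | time |
|---|---|---|---|---|
| gamma | 2 µM | 2.9 µM | the very flask that is asked about, followed so far; the fed solution adds 0.50 times the starting volume |  |
| epsilon | 2 µM | 1.4 µM | run made earlier; the fed solution adds 0.50 times the starting volume |  |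
| flask | 2.0 µM | 2.9 µM | the fed solution adds 0.50 times the starting volume | 8.0 min |

| run | time / min | monomer in chains / % | free monomer / % |
|---|---|---|---|
| gamma | 0.667 | 0.2 | 21.1 |
| gamma | 1.33 | 1.0 | 43.0 |
| gamma | 2.00 | 3.1 | 64.5 |
| gamma | 2.50 | 3.6 | 80.1 |
| gamma | 3.00 | 5.1 | 94.9 |
| gamma | 4.00 | 7.5 | 92.0 |
| epsilon | 1.00 | 3.6 | 30.5 |
| epsilon | 2.00 | 11.0 | 55.3 |
| epsilon | 3.00 | 21.7 | 77.5 |
| epsilon | 4.00 | 32.9 | 66.8 |
| epsilon | 5.00 | 42.3 | 57.9 |
| epsilon | 6.00 | 50.2 | 49.6 |

(scatter of a reading: 0.5 percentage points)

* amount of monomer in chains in the flask at 8.0 min, in percent of the free monomer charged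
* amount of free monomer in the flask at 8.0 min, in percent of the free monomer charged

Climb the ladder of times from the short end. On the lowest rung, take it as my own assumption that the contest for the initiator is over before the first gamma reading at 0.667 min, leaving a fixed [living end]. On the next rung stands the feed: a portion of free monomer enters on average at mid-feed, so start the growth clock at 1.50 min. Above that, read the growth constant, the pseudo-first-order constant k3[living end], as ln(1/(1 − chain share)) divided by the time since mid-feed, 0.0312 min⁻¹ from gamma at 4.00 min. The same reading on epsilon at 6.00 min gives 0.155 min⁻¹, which is 4.97 times larger. Its inverse for gamma, 32.1 min, is longer than the 8.0 min asked about, so expect the flask to be still early in its growth: my reckoning gives 18.3% in chains.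

The forecast, made from these runs, says 18% in chains and 82% free, holding that “the living-end level is again constant”; my own figure, counted from mid-feed, stands slightly higher in chains than the forecast's.

The flask gives 18.7% in chains and 81.3% free, with 6.23 × 10⁻⁸ M of living end at 8.00 min, the same as at 3.00 min.

    initiator + impurity → spent initiator A (k = 1.80 × 10⁵ M⁻¹ s⁻¹)
    initiator → spent initiator B (k = 0.0240 s⁻¹)
    free monomer + living end → monomer in chains + living end, rate k3*[living end]*[free monomer] (k = 8300 M⁻¹ s⁻¹)
    free monomer + initiator → living end + monomer in chains (k = 5100 M⁻¹ s⁻¹)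

By the same reckoning, those chains give 0.0318 min⁻¹ for the flask. Now carry 0.0312 min⁻¹ to the neighbouring flask charged with 8.0 × 10⁻⁵ M of free monomer: assuming that [living end] follows the monomer charge, scale it by the charge ratio 0.400, which gives 0.0125 min⁻¹ and a reckoned 7.79% in chains at 8.0 min. That neighbour holds 2.86 × 10⁻⁸ M of living end, 0.459 of the flask's level, and stands higher in chains than the reckoning, with 90.9% free and 9.13% in chains.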